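**Retrosynthetic overview**

1. The target is opened at the ester C–O bond into diene diol 14 and the (Z)-4-silyloxycinnamic acid 17 (aryl alkyne, CO2, cis-semihydrogenation).
2. The 2-substituted 1,3-diene comes from a C-12 bromide and the 2-butadienyl Grignard reagent (copper-catalysed sp3–sp2 coupling).
3. Key bond: the tertiary C-8–O bond is made on the finished bicycle by a bromine-relayed hydration of the 7-ene, which sets C-8 trans to the C-9 side chain.
4. Both rings are formed in one epoxide-initiated cation–olefin bicyclisation (ring A first, then ring B). The Sharpless epoxide sets C-3/C-4 and, through the chair array, C-5/C-10; the (Z)-alkene sets C-9; the C-3 oxygen is then removed.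
5. The acyclic chain comes from geranyl bromide and pent-3-yn-1-ol, with a directed carbomagnesiation for the (Z)-alkene and allylic oxidation at the terminal (E)-methyl group.

Assumption: the configuration is taken exactly as written, (4S,5S,8R,9R,10R) in labdane numbering (C-18 = oxygenated carbon on C-4, C-17 = methyl on C-8, C-20 = methyl on C-10). This is the 5,10-diepimer of the usual labdan-8-ol series, so sclareol-type chiral-pool materials are not used.

**Route**

Step 1
Reactants: 1 pent-3-yn-1-ol; 2 geranyl bromide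
Product: 3 (7E)-8,12-dimethyltrideca-7,11-dien-3-yn-1-ol
Conditions: n-BuLi (1.0 equiv), then s-BuLi (1.1 equiv), TMEDA, THF, −78 → −20 °C; then 2, −78 → 0 °C; H2O
Reagents that add atoms: none
Why: The O,C-dilithio derivative of 1 (alkoxide plus propargylic carbanion at the methyl group) is alkylated at carbon by the allylic bromide in an SN2 reaction (propargylic dianion alkylation), which keeps the (E)-alkene of the geranyl unit.

Step 2
Reactants: 3 (7E)-8,12-dimethyltrideca-7,11-dien-3-yn-1-ol
Product: 4 (3Z,7E)-4,8,12-trimethyltrideca-3,7,11-trien-1-ol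
Conditions: MeMgBr (4 equiv), Fe(acac)3 (10 mol%), THF, −78 → 0 °C; then H2O
Reagents that add atoms: methylmagnesium bromide, C[Mg]Br
Why: Alkoxide-directed, iron-catalysed syn-carbomagnesiation of the homopropargylic alcohol puts methyl on the distal alkyne carbon and magnesium on the proximal one, so protonolysis gives the trisubstituted alkene with the long chain cis to CH2CH2OH, i.e. (3Z).

Step 3
Reactants: 4 (3Z,7E)-4,8,12-trimethyltrideca-3,7,11-trien-1-ol
Product: 5 (3Z,7E)-1-bromo-4,8,12-trimethyltrideca-3,7,11-triene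
Conditions: CBr4, PPh3, CH2Cl2, 0 °C
Reagents that add atoms: carbon tetrabromide, BrC(Br)(Br)Br
Why: Appel bromination converts the primary alcohol into the bromide under neutral conditions without touching the trisubstituted alkenes.

Step 4
Reactants: 5 (3Z,7E)-1-bromo-4,8,12-trimethyltrideca-3,7,11-triene
Product: 6 (2E,6E,10Z)-13-bromo-2,6,10-trimethyltrideca-2,6,10-trien-1-ol
Conditions: SeO2 (0.3 equiv), t-BuOOH (3 equiv), salicylic acid (0.1 equiv), CH2Cl2, 20 °C
Reagents that add atoms: tert-butyl hydroperoxide, CC(C)(C)OO (oxygen relayed by catalytic selenium dioxide, O=[Se]=O)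
Why: SeO2-catalysed allylic hydroxylation (ene reaction, then [2,3]-sigmatropic shift) is selective for the (E)-methyl group of the terminal isopropylidene unit and gives the (2E)-allylic alcohol.

Step 5
Reactants: 6 (2E,6E,10Z)-13-bromo-2,6,10-trimethyltrideca-2,6,10-trien-1-ol
Product: 8 triethyl{[(2R,3R)-3-[(3E,7Z)-10-bromo-3,7-dimethyldeca-3,7-dien-1-yl]-2-methyloxiran-2-yl]methoxy}silane, via epoxy alcohol 7 (not isolated)
Conditions: Ti(OiPr)4 (10 mol%), D-(−)-diethyl tartrate (12 mol%), t-BuOOH (2 equiv), 4 Å sieves, CH2Cl2, −20 °C; then Et3SiCl, Et3N, DMAP, −20 → 0 °C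
Reagents that add atoms: tert-butyl hydroperoxide, CC(C)(C)OO; chlorotriethylsilane, CC[Si](Cl)(CC)CC
Why: Katsuki–Sharpless asymmetric epoxidation with D-(−)-diethyl tartrate epoxidises only the allylic-alcohol alkene and sets both epoxide centres as (2R,3R), and the primary alcohol is silylated in the same pot (in situ derivatisation) so that it cannot interfere in the next step.

Step 6
Reactants: 8 triethyl{[(2R,3R)-3-[(3E,7Z)-10-bromo-3,7-dimethyldeca-3,7-dien-1-yl]-2-methyloxiran-2-yl]methoxy}silane
Product: 9 (3R,4S,5S,9S,10S)-12-bromo-18-(triethylsilyloxy)-13,14,15,16-tetranorlabd-7-en-3-ol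
Conditions: MeAlCl2 (1.5 equiv), CH2Cl2, −78 °C, 30 min; then Et3N, aq. NaHCO3
Reagents that add atoms: none
Why: Lewis-acid opening of the epoxide at its quaternary carbon with anti attack by the (E)-alkene and then by the (Z)-alkene through a chair–chair array (Stork–Eschenmoser epoxy-polyene bicyclisation, ring A then ring B) transfers the epoxide configuration to C-3 and C-4 (CH2OSi equatorial), gives the trans ring fusion at C-5/C-10 from the (E)-alkene, puts the bromoethyl chain axial at C-9 from the (Z)-alkene, and ends by proton loss to the 7-ene.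

Step 7
Reactants: 9 (3R,4S,5S,9S,10S)-12-bromo-18-(triethylsilyloxy)-13,14,15,16-tetranorlabd-7-en-3-ol
Product: 10 (4S,5S,9S,10S)-12-bromo-18-(triethylsilyloxy)-13,14,15,16-tetranorlabda-2,7-diene
Conditions: Burgess reagent (2.5 equiv), PhMe, 60 °C
Reagents that add atoms: none
Why: Burgess syn-elimination (sulfamate ester, Ei) of the secondary 3-hydroxyl group can only go towards C-2 and removes the oxygen that the epoxide left at C-3.

Step 8
Reactants: 10 (4S,5S,9S,10S)-12-bromo-18-(triethylsilyloxy)-13,14,15,16-tetranorlabda-2,7-diene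
Product: 12 (4S,5S,8R,9R,10R)-12-bromo-13,14,15,16-tetranorlabd-2-ene-8,18-diol, via bromolanium triflate 11 (not isolated)
Conditions: CF3SO3H (10 mol%), H2O (10 equiv), (CF3)2CHOH/CH2Cl2 (4:1), −20 → 0 °C; then aq. NaHCO3
Reagents that add atoms: water, O
Why: Proposed new method: bromine-relayed trans-hydration, in which Markovnikov protonation of the 7-ene gives the tertiary C-8 cation whose empty orbital is parallel to the axial C-9–C-11 bond, so the C-12 bromine closes a five-membered bromolanium ion on the face of C-8 cis to the side chain and water then opens it at the tertiary carbon with inversion, placing the new C–O bond axial and trans to the side chain (8R) while the same aqueous acid hydrolyses the triethylsilyl ether; the closest known reaction types are acid-catalysed alkene hydration, 1,4-halogen participation through five-membered halonium ions in solvolysis, and the anti (Fürst–Plattner) opening of halonium ions.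

Step 9
Reactants: 12 (4S,5S,8R,9R,10R)-12-bromo-13,14,15,16-tetranorlabd-2-ene-8,18-diol
Product: 13 (4S,5S,8R,9R,10R)-12-bromo-13,14,15,16-tetranorlabdane-8,18-diol
Conditions: H2 (1 atm), [Ir(cod)(PCy3)(py)]PF6 (3 mol%), CH2Cl2, 20 °C
Reagents that add atoms: none
Why: Homogeneous catalytic hydrogenation saturates the only remaining alkene (C-2/C-3) and leaves the alkyl bromide and both hydroxyl groups untouched; no stereocentre is formed.

Step 10
Reactants: 13 (4S,5S,8R,9R,10R)-12-bromo-13,14,15,16-tetranorlabdane-8,18-diol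
Product: 14 (4S,5S,8R,9R,10R)-labda-13(16),14-diene-8,18-diol
Conditions: CH2=CH–C(MgCl)=CH2 (3.5 equiv, from chloroprene and Mg in THF), Li2CuCl4 (5 mol%), THF, −10 → 20 °C; then H2O
Reagents that add atoms: buta-1,3-dien-2-ylmagnesium chloride, C=CC(=C)[Mg]Cl
Why: Li2CuCl4-catalysed coupling of the primary alkyl bromide with the 2-butadienyl Grignard reagent (Kochi-type sp3–sp2 cross-coupling) forms the C-12–C-13 bond and installs the 2-substituted 1,3-diene in one step, the two hydroxyl groups being carried as magnesium alkoxides.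

Step 11
Reactants: 15 tert-butyl(4-ethynylphenoxy)dimethylsilane
Product: 16 3-[4-(tert-butyldimethylsilyloxy)phenyl]prop-2-ynoic acid
Conditions: n-BuLi, THF, −78 °C; CO2; then cold 1 M HCl
Reagents that add atoms: carbon dioxide, O=C=O
Why: Deprotonation of the terminal alkyne and carboxylation of the lithium acetylide gives the arylpropiolic acid.

Step 12
Reactants: 16 3-[4-(tert-butyldimethylsilyloxy)phenyl]prop-2-ynoic acid
Product: 17 (2Z)-3-[4-(tert-butyldimethylsilyloxy)phenyl]prop-2-enoic acid
Conditions: H2 (1 atm), Pd/CaCO3 poisoned with Pb(OAc)2, quinoline, EtOAc, 20 °C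
Reagents that add atoms: none
Why: cis-Semihydrogenation over the lead-poisoned palladium catalyst adds H2 syn to the alkyne and sets the (Z)-alkene.

Step 13
Reactants: 14 (4S,5S,8R,9R,10R)-labda-13(16),14-diene-8,18-diol; 17 (2Z)-3-[4-(tert-butyldimethylsilyloxy)phenyl]prop-2-enoic acid
Product: 18 (4S,5S,8R,9R,10R)-8-hydroxylabda-13(16),14-dien-18-yl (2Z)-3-[4-(tert-butyldimethylsilyloxy)phenyl]prop-2-enoate
Conditions: DCC (1.2 equiv), DMAP (0.1 equiv), CH2Cl2, 0 → 20 °C
Reagents that add atoms: none
Why: Steglich esterification forms the ester C–O bond at the primary C-18 hydroxyl, the tertiary C-8 hydroxyl being unreactive, and the mild conditions keep the (Z)-alkene.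

Step 14
Reactants: 18 (4S,5S,8R,9R,10R)-8-hydroxylabda-13(16),14-dien-18-yl (2Z)-3-[4-(tert-butyldimethylsilyloxy)phenyl]prop-2-enoate
Product: 19 (4S,5S,8R,9R,10R)-8-hydroxylabda-13(16),14-dien-18-yl (2Z)-3-(4-hydroxyphenyl)prop-2-enoate
Conditions: Bu4NF (1.1 equiv), AcOH (1.2 equiv), THF, 0 °C
Reagents that add atoms: none
Why: Buffered fluoride cleaves the aryl silyl ether (desilylation) and leaves the ester, the (Z)-alkene, the diene and the tertiary alcohol intact.

**Compound list**

1 | pent-3-yn-1-ol | CC#CCCO | starting material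
2 | geranyl bromide, (2E)-1-bromo-3,7-dimethylocta-2,6-diene | CC(C)=CCC/C(C)=C/CBr | starting material
3 | (7E)-8,12-dimethyltrideca-7,11-dien-3-yn-1-ol | CC(C)=CCC/C(C)=C/CCC#CCCO | intermediate
4 | (3Z,7E)-4,8,12-trimethyltrideca-3,7,11-trien-1-ol | CC(C)=CCC/C(C)=C/CC/C(C)=C\CCO | intermediate
5 | (3Z,7E)-1-bromo-4,8,12-trimethyltrideca-3,7,11-triene | CC(C)=CCC/C(C)=C/CC/C(C)=C\CCBr | intermediate
6 | (2E,6E,10Z)-13-bromo-2,6,10-trimethyltrideca-2,6,10-trien-1-ol | OC/C(C)=C/CC/C(C)=C/CC/C(C)=C\CCBr | intermediate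
7 | [(2R,3R)-3-[(3E,7Z)-10-bromo-3,7-dimethyldeca-3,7-dien-1-yl]-2-methyloxiran-2-yl]methanol | OC[C@@]1(C)O[C@@H]1CC/C(C)=C/CC/C(C)=C\CCBr | intermediate (not isolated)
8 | triethyl{[(2R,3R)-3-[(3E,7Z)-10-bromo-3,7-dimethyldeca-3,7-dien-1-yl]-2-methyloxiran-2-yl]methoxy}silane | CC[Si](CC)(CC)OC[C@@]1(C)O[C@@H]1CC/C(C)=C/CC/C(C)=C\CCBr | intermediate
9 | (3R,4S,5S,9S,10S)-12-bromo-18-(triethylsilyloxy)-13,14,15,16-tetranorlabd-7-en-3-ol (trans-decalin; 3-OH and CH2OSi equatorial; bromoethyl chain axial, trans to the C-10 methyl) | BrCC[C@@H]1[C@]2(C)CC[C@@H](O)[C@](C)(CO[Si](CC)(CC)CC)[C@H]2CC=C1C | intermediate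
10 | (4S,5S,9S,10S)-12-bromo-18-(triethylsilyloxy)-13,14,15,16-tetranorlabda-2,7-diene | BrCC[C@@H]1[C@]2(C)CC=C[C@](C)(CO[Si](CC)(CC)CC)[C@H]2CC=C1C | intermediate
11 | bromolanium triflate: five-membered cyclic bromonium ion joining C-8 and C-12 of protonated 10, bromine on the face of C-8 cis to the C-9 side chain | [Br+]1CC[C@@H]2[C@]3(C)CC=C[C@](C)(CO[Si](CC)(CC)CC)[C@H]3CC[C@@]21C.[O-]S(=O)(=O)C(F)(F)F | intermediate (not isolated)
12 | (4S,5S,8R,9R,10R)-12-bromo-13,14,15,16-tetranorlabd-2-ene-8,18-diol | BrCC[C@@H]1[C@]2(C)CC=C[C@](C)(CO)[C@H]2CC[C@@]1(C)O | intermediate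
13 | (4S,5S,8R,9R,10R)-12-bromo-13,14,15,16-tetranorlabdane-8,18-diol | BrCC[C@@H]1[C@]2(C)CCC[C@](C)(CO)[C@H]2CC[C@@]1(C)O | intermediate
14 | (4S,5S,8R,9R,10R)-labda-13(16),14-diene-8,18-diol | C=CC(=C)CC[C@@H]1[C@]2(C)CCC[C@](C)(CO)[C@H]2CC[C@@]1(C)O | intermediate
15 | tert-butyl(4-ethynylphenoxy)dimethylsilane | C#Cc1ccc(O[Si](C)(C)C(C)(C)C)cc1 | starting material
16 | 3-[4-(tert-butyldimethylsilyloxy)phenyl]prop-2-ynoic acid | OC(=O)C#Cc1ccc(O[Si](C)(C)C(C)(C)C)cc1 | intermediate
17 | (2Z)-3-[4-(tert-butyldimethylsilyloxy)phenyl]prop-2-enoic acid | OC(=O)/C=C\c1ccc(O[Si](C)(C)C(C)(C)C)cc1 | intermediate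
18 | (4S,5S,8R,9R,10R)-8-hydroxylabda-13(16),14-dien-18-yl (2Z)-3-[4-(tert-butyldimethylsilyloxy)phenyl]prop-2-enoate | C=CC(=C)CC[C@@H]1[C@]2(C)CCC[C@](C)(COC(=O)/C=C\c3ccc(O[Si](C)(C)C(C)(C)C)cc3)[C@H]2CC[C@@]1(C)O | intermediate
19 | (4S,5S,8R,9R,10R)-8-hydroxylabda-13(16),14-dien-18-yl (2Z)-3-(4-hydroxyphenyl)prop-2-enoate | C=CC(=C)CC[C@@H]1[C@]2(C)CCC[C@](C)(COC(=O)/C=C\c3ccc(O)cc3)[C@H]2CC[C@@]1(C)O | target

**Step count and risks**

Total: 14 steps (12 in the main line, 2 for acid 17). Longest linear sequence: 12 steps (steps 1–10, 13, 14).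

The three steps most likely to fail are steps 6, 7 and 8.

Step 6, the bicyclisation. The epoxide may rearrange to a ketone, the cascade may stop after ring A, or the C-8 cation may be captured instead of losing a proton. Alkene regioisomers from proton loss and any C-8 alcohol are tolerated, because step 7 dehydrates the alcohol and step 8 protonates every such alkene to the same C-8 cation. The fallback changes from a cationic to a radical ring closure; it sets out from 8 and comes back at 12. Compound 8 is treated with Cp2TiCl (trivalent titanium, made from Cp2TiCl2 and Mn dust, with Me3SiCl and 2,4,6-collidine in THF). Homolytic epoxide opening gives the C-4 radical, which closes ring A and ring B through the same chair–chair array, with the larger silyloxymethyl group equatorial, and ends by hydrogen loss to the exocyclic alkene, (3R,4S,5S,9S,10S)-12-bromo-18-(triethylsilyloxy)-13,14,15,16-tetranorlabd-8(17)-en-3-ol F1. Burgess dehydration as in step 7 gives the 2,8(17)-diene F2, and the conditions of step 8 convert F2 into 12.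

Step 7, the Burgess dehydration. The equatorial hydroxyl group next to the quaternary C-4 may ionise and give ring A rearrangement instead of clean elimination. The fallback removes the oxygen through the ketone; it sets out from 9 and comes back at 10. Dess–Martin periodinane oxidises 9 to the 3-ketone F3. KN(SiMe3)2 and PhNTf2 at −78 °C give the enol triflate F4, since only C-2 can enolise. Reduction with Pd(OAc)2, PPh3, Bu3N and HCO2H replaces the triflate by hydrogen and gives 10.

Step 8, the proposed bromine-relayed hydration. Water may capture the open C-8 cation before the bromine bridges, or the cation may undergo hydride or methyl shifts. Two things work in its favour: the axial C–O bond is also what trans-diaxial Markovnikov addition to the 7-ene gives, and the 8R alcohol is the more stable C-8 epimer because the C-17 methyl avoids the 1,3-diaxial contact with C-20. The fallback uses known chemistry; it sets out from 10 and comes back at 13. Hydrogenation with H2 and RhCl(PPh3)3 reduces only the disubstituted C-2/C-3 alkene and gives the 7-ene F5. Oxymercuration–demercuration (Hg(OAc)2, THF/H2O, 0 °C; then NaBH4, NaOH) adds water in the Markovnikov, anti and trans-diaxial sense and gives the 8R tertiary alcohol F6. AcOH/THF/H2O removes the triethylsilyl group and gives 13.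

Further compounds
F1 | step 6 | (3R,4S,5S,9S,10S)-12-bromo-18-(triethylsilyloxy)-13,14,15,16-tetranorlabd-8(17)-en-3-ol | BrCC[C@@H]1[C@]2(C)CC[C@@H](O)[C@](C)(CO[Si](CC)(CC)CC)[C@H]2CCC1=C
F2 | step 6 | (4S,5S,9S,10S)-12-bromo-18-(triethylsilyloxy)-13,14,15,16-tetranorlabda-2,8(17)-diene | BrCC[C@@H]1[C@]2(C)CC=C[C@](C)(CO[Si](CC)(CC)CC)[C@H]2CCC1=C
F3 | step 7 | 3-ketone of 9, (4S,5S,9S,10S)-12-bromo-18-(triethylsilyloxy)-13,14,15,16-tetranorlabd-7-en-3-one | BrCC[C@@H]1[C@]2(C)CCC(=O)[C@](C)(CO[Si](CC)(CC)CC)[C@H]2CC=C1C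
F4 | step 7 | enol triflate of F3, (4S,5S,9S,10S)-12-bromo-18-(triethylsilyloxy)-13,14,15,16-tetranorlabda-2,7-dien-3-yl trifluoromethanesulfonate | BrCC[C@@H]1[C@]2(C)CC=C(OS(=O)(=O)C(F)(F)F)[C@](C)(CO[Si](CC)(CC)CC)[C@H]2CC=C1C
F5 | step 8 | (4S,5S,9S,10S)-12-bromo-18-(triethylsilyloxy)-13,14,15,16-tetranorlabd-7-ene | BrCC[C@@H]1[C@]2(C)CCC[C@](C)(CO[Si](CC)(CC)CC)[C@H]2CC=C1C
F6 | step 8 | (4S,5S,8R,9R,10R)-12-bromo-18-(triethylsilyloxy)-13,14,15,16-tetranorlabdan-8-ol | BrCC[C@@H]1[C@]2(C)CCC[C@](C)(CO[Si](CC)(CC)CC)[C@H]2CC[C@@]1(C)O
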